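The route rests on one disconnection, the lactone bond O1–C9'. Without O1, C9' and C8 would both be CH2 groups tied to the carbonyl carbon C9, and C8' (bearing H and the ring B carbinol carbon C7') would be the prochiral C3 of a cyclobutanone. A catalyst-controlled Baeyer–Villiger oxidation exploits this hidden symmetry: in one operation it inserts O1, enlarges the four-membered ring to the gamma-lactone and fixes C8'. Its precursor, a cyclobutanone, contains only the (R)-C7' silyl ether and benzyl-protected ring B, and its ketone is unmasked from an exocyclic methylene without acid. Ring A follows by trans-selective enolate benzylation, ring C by an Evans syn-aldol giving the threo arylglycerol ether.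

Key step: step 6

Remarks on the chemistry:
- Numbering: lactone oxygen O1; C9 carbonyl, C8 alpha carbon, C7 its benzylic CH2 (ring A); C8' beta carbon, C9' the OCH2, C7' the carbinol carbon (ring B); C7'', C8'', C9'' the arylglycerol chain (ring C). TBS = tert-butyldimethylsilyl.
- Configuration read from the target structure: 8R, 8'R, 7'R, 7''S, 8''S; the C8 and C8' substituents are trans and the arylglycerol is threo (syn). The cyclobutanone and the lactone of the key step therefore need C7' = R and C8' = R.
- Assumption: the sense of induction of the chiral phosphoric acid on this substrate cannot be predicted with certainty. The antipode that gives the 8'R lactone would be fixed by one pair of test reactions; the (S)-acid is written.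
- Design remark: the ring ketone is carried as an exocyclic methylene, not as a ketal. Hydrolysis of a cyclobutanone ketal needs strong aqueous acid, which the p-alkoxybenzylic silyl ether would not survive; oxidative cleavage frees the ketone at neutral pH.

Step 1
Reactants: 1 4-bromo-2-methoxyphenol
Product: 2 1-(benzyloxy)-4-bromo-2-methoxybenzene
Conditions: BnBr, K2CO3, DMF, rt
Reagents that add atoms: benzyl bromide, BrCc1ccccc1
Why: Williamson ether synthesis, in which the phenoxide formed by K2CO3 displaces bromide from benzyl bromide by SN2 while the aryl bromide is inert.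

Step 2
Reactants: 2 1-(benzyloxy)-4-bromo-2-methoxybenzene; 3 3-methylidenecyclobutane-1-carbonitrile
Product: 6 [4-(benzyloxy)-3-methoxyphenyl](3-methylidenecyclobutyl)methanone, via arylmagnesium bromide 4 (not isolated), via bromomagnesium ketimine 5 (not isolated)
Conditions: Mg, THF, reflux; then 3, CuBr (2 mol%), THF, reflux; then 1 M aq. HCl, 0 °C to rt
Reagents that add atoms: water, O
Why: Grignard addition to a nitrile, in which the arylmagnesium bromide adds once to the C≡N bond (CuBr favours addition over alpha-deprotonation) and stops at the N-magnesio ketimine, which brief cold aqueous acid hydrolyses to the ketone without isomerising the exocyclic alkene.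

Step 3
Reactants: 6 [4-(benzyloxy)-3-methoxyphenyl](3-methylidenecyclobutyl)methanone
Product: 7 (R)-[4-(benzyloxy)-3-methoxyphenyl](3-methylidenecyclobutyl)methanol
Conditions: (S)-1-methyl-3,3-diphenyltetrahydro-1H,3H-pyrrolo[1,2-c][1,3,2]oxazaborole (15 mol%), catecholborane, toluene, −78 to −40 °C; then MeOH, aq. NaOH wash
Reagents that add atoms: none
Why: Corey–Bakshi–Shibata reduction, in which the (S)-oxazaborolidine binds the ketone oxygen on the side of the smaller cyclobutyl group and delivers hydride from nitrogen-bound catecholborane to the Si face, setting C7' as (R) in the same sense as for aryl methyl ketones, while catecholborane does not hydroborate the isolated alkene at low temperature.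

Step 4
Reactants: 7 (R)-[4-(benzyloxy)-3-methoxyphenyl](3-methylidenecyclobutyl)methanol
Product: 8 tert-butyl{(R)-[4-(benzyloxy)-3-methoxyphenyl](3-methylidenecyclobutyl)methoxy}dimethylsilane
Conditions: TBSCl, imidazole, DMF, rt
Reagents that add atoms: tert-butyldimethylsilyl chloride, CC(C)(C)[Si](C)(C)Cl
Why: Silylation through the N-silylimidazolium ion converts the secondary benzylic alcohol into a base-stable ether that also blocks oxidation and ionisation at C7' in the following steps.

Step 5
Reactants: 8 tert-butyl{(R)-[4-(benzyloxy)-3-methoxyphenyl](3-methylidenecyclobutyl)methoxy}dimethylsilane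
Product: 9 3-[(R)-[4-(benzyloxy)-3-methoxyphenyl](tert-butyldimethylsilyloxy)methyl]cyclobutan-1-one
Conditions: OsO4 (2 mol%), NaIO4, 2,6-lutidine, 1,4-dioxane/H2O (3:1), rt
Reagents that add atoms: osmium tetroxide, O=[Os](=O)(=O)=O; sodium periodate (terminal oxidant), [Na+].[O-]I(=O)(=O)=O
Why: Lemieux–Johnson oxidation, in which OsO4 dihydroxylates the only alkene and NaIO4 cleaves the diol and regenerates OsO4, so the cyclobutanone is released at neutral pH where the electron-rich benzylic silyl ether and the arene are untouched.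

Step 6
Reactants: 9 3-[(R)-[4-(benzyloxy)-3-methoxyphenyl](tert-butyldimethylsilyloxy)methyl]cyclobutan-1-one
Product: 11 (4R)-4-[(R)-[4-(benzyloxy)-3-methoxyphenyl](tert-butyldimethylsilyloxy)methyl]oxolan-2-one, via Criegee adduct 10 (not isolated)
Conditions: (S)-3,3'-di(pyren-1-yl)-5,5',6,6',7,7',8,8'-octahydro-1,1'-binaphthyl-2,2'-diyl hydrogen phosphate (10 mol%), 30% aq. H2O2 (1.5 equiv), CHCl3, −40 °C
Reagents that add atoms: hydrogen peroxide, OO
Why: The phosphoric acid activates the strained ketone and hydrogen peroxide by hydrogen bonding, peroxide adds to give Criegee adduct 10 held in the chiral phosphate pocket, and one of the two diastereotopic ring CH2 groups migrates from carbon to oxygen antiperiplanar to the breaking O–O bond while water leaves. The closest known reaction type is the chiral Brønsted acid/H2O2 Baeyer–Villiger desymmetrisation of 3-substituted cyclobutanones. The five-membered lactone ring is not closed by a cyclisation but by a 1,2-shift ring expansion of the four-membered ring, in which C9' moves from C9 to the new O1 with retention and the O1–C9' bond is formed. C8' becomes stereogenic only in this step and is controlled by the catalyst, which selects the CH2 group that migrates; the preset (R)-C7' centre acts as a matched or mismatched secondary bias, and because it makes the two possible lactones diastereomers, a minor isomer should be removable by chromatography. The step needs group selectivity between the two CH2 arms and chemoselectivity for the ketone over the electron-rich arene; the release of cyclobutanone strain makes the ketone by far the fastest site for peroxide at −40 °C, the bulky silyloxy(aryl)methyl group at C3 gives the catalyst a large steric handle, and the weakly acidic, metal-free medium leaves the benzylic silyl ether and the benzyl ether intact.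

Step 7
Reactants: 12 vanillin (4-hydroxy-3-methoxybenzaldehyde)
Product: 13 4-(tert-butyldimethylsilyloxy)-3-methoxybenzaldehyde
Conditions: TBSCl, imidazole, CH2Cl2, rt
Reagents that add atoms: tert-butyldimethylsilyl chloride, CC(C)(C)[Si](C)(C)Cl
Why: Standard phenol silylation through the N-silylimidazolium ion, which leaves the aldehyde untouched.

Step 8
Reactants: 13 4-(tert-butyldimethylsilyloxy)-3-methoxybenzaldehyde
Product: 14 [4-(tert-butyldimethylsilyloxy)-3-methoxyphenyl]methanol
Conditions: NaBH4, MeOH, 0 °C
Reagents that add atoms: none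
Why: Borohydride reduction of an aromatic aldehyde to the benzyl alcohol, short and cold enough for the aryl silyl ether to survive.

Step 9
Reactants: 14 [4-(tert-butyldimethylsilyloxy)-3-methoxyphenyl]methanol
Product: 15 [4-(bromomethyl)-2-methoxyphenoxy](tert-butyl)dimethylsilane
Conditions: CBr4, PPh3, CH2Cl2, 0 °C; used at once
Reagents that add atoms: carbon tetrabromide, BrC(Br)(Br)Br
Why: Appel reaction, in which bromide displaces the alkoxyphosphonium ion under neutral conditions and so avoids the acid that would ionise this electron-rich benzylic position.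

Step 10
Reactants: 11 (4R)-4-[(R)-[4-(benzyloxy)-3-methoxyphenyl](tert-butyldimethylsilyloxy)methyl]oxolan-2-one; 15 [4-(bromomethyl)-2-methoxyphenoxy](tert-butyl)dimethylsilane
Product: 17 (3R,4R)-4-[(R)-[4-(benzyloxy)-3-methoxyphenyl](tert-butyldimethylsilyloxy)methyl]-3-[4-(tert-butyldimethylsilyloxy)-3-methoxybenzyl]oxolan-2-one, via lithium enolate 16 (not isolated)
Conditions: LiN(SiMe3)2 (1.1 equiv), THF, −78 °C; then 15, DMPU, −78 to −40 °C
Reagents that add atoms: none
Why: Alkylation of a lactone lithium enolate, in which the benzyl bromide approaches the planar enolate from the face opposite the bulky C8' substituent and so sets C8 as (R) with the two ring substituents trans, while no leaving group sits beta to the enolate carbon and elimination cannot compete.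

Step 11
Reactants: 17 (3R,4R)-4-[(R)-[4-(benzyloxy)-3-methoxyphenyl](tert-butyldimethylsilyloxy)methyl]-3-[4-(tert-butyldimethylsilyloxy)-3-methoxybenzyl]oxolan-2-one
Product: 18 (3R,4R)-4-[(R)-(tert-butyldimethylsilyloxy)(4-hydroxy-3-methoxyphenyl)methyl]-3-[4-(tert-butyldimethylsilyloxy)-3-methoxybenzyl]oxolan-2-one
Conditions: H2 (1 atm), Pd/C (10 wt% Pd on carbon), EtOAc, rt
Reagents that add atoms: none
Why: Hydrogenolysis of the aryl benzyl ether on palladium frees the ring B phenol, while the aryl and benzylic silyl ethers and the lactone are not cleaved in ethyl acetate at atmospheric pressure.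

Step 12
Reactants: 19 (R)-4-benzyloxazolidin-2-one; 20 bromoacetyl bromide
Product: 22 (R)-4-benzyl-3-(bromoacetyl)oxazolidin-2-one, via lithium oxazolidinide 21 (not isolated)
Conditions: n-BuLi, THF, −78 °C; then 20, −78 to 0 °C
Reagents that add atoms: none
Why: N-Acylation of the lithiated oxazolidinone, in which the amide anion attacks the acyl bromide (far more electrophilic than the alkyl bromide) and the stereocentre of the auxiliary is not involved.

Step 13
Reactants: 18 (3R,4R)-4-[(R)-(tert-butyldimethylsilyloxy)(4-hydroxy-3-methoxyphenyl)methyl]-3-[4-(tert-butyldimethylsilyloxy)-3-methoxybenzyl]oxolan-2-one; 22 (R)-4-benzyl-3-(bromoacetyl)oxazolidin-2-one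
Product: 23 (R)-4-benzyl-3-{[2-methoxy-4-((R)-(tert-butyldimethylsilyloxy){(3R,4R)-4-[4-(tert-butyldimethylsilyloxy)-3-methoxybenzyl]-5-oxooxolan-3-yl}methyl)phenoxy]acetyl}oxazolidin-2-one
Conditions: K2CO3, acetone, rt
Reagents that add atoms: none
Why: Williamson-type SN2 reaction, in which the ring B phenoxide displaces the activated alpha-bromide of the imide under mild anhydrous carbonate conditions that leave the lactone, the imide and the silyl ethers alone.

Step 14
Reactants: 23 the ring B aryloxyacetyl imide of step 13; 13 4-(tert-butyldimethylsilyloxy)-3-methoxybenzaldehyde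
Product: 26 (R)-4-benzyl-3-[(2R,3S)-3-[4-(tert-butyldimethylsilyloxy)-3-methoxyphenyl]-3-hydroxy-2-(ring B aryloxy)propanoyl]oxazolidin-2-one (ring B aryloxy = the phenoxy group of 23), via dibutylboron enolate 24 (not isolated), via dibutylboron aldolate 25 (not isolated)
Conditions: Bu2BOTf (1.2 equiv), iPr2NEt (1.4 equiv), CH2Cl2, −78 to 0 °C; then 13, −78 to 0 °C; then pH 7 buffer, MeOH, 30% H2O2, 0 °C
Reagents that add atoms: none
Why: Evans syn-aldol reaction, in which Bu2BOTf and iPr2NEt form the (Z)-boron enolate of the imide only (an amine base does not enolise the lactone), which reacts through a chair Zimmerman–Traxler transition state on the enolate face opposite the benzyl group of the (R)-auxiliary and so sets C8'' and C7'' together as the (2R,3S) syn adduct, the threo arylglycerol arrangement.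

Step 15
Reactants: 26 the syn-aldol adduct of step 14
Product: 27 (3R,4R)-4-[(R)-(tert-butyldimethylsilyloxy){4-[(1S,2S)-1-[4-(tert-butyldimethylsilyloxy)-3-methoxyphenyl]-1,3-dihydroxypropan-2-yl]oxy-3-methoxyphenyl}methyl]-3-[4-(tert-butyldimethylsilyloxy)-3-methoxybenzyl]oxolan-2-one
Conditions: NaBH4, THF/H2O (4:1), 0 °C
Reagents that add atoms: none
Why: Reductive cleavage of the N-acyloxazolidinone by borohydride in wet THF, in which the alpha-aryloxy imide carbonyl is much more electrophilic than the lactone and is reduced selectively to the primary alcohol, no stereocentre is touched, and C8'' is now named (S) only because the CIP priorities change.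

Step 16
Reactants: 27 the tris-silyl diol of step 15
Product: 28 (3R,4R)-4-[(R)-hydroxy{4-[(1S,2S)-1,3-dihydroxy-1-(4-hydroxy-3-methoxyphenyl)propan-2-yl]oxy-3-methoxyphenyl}methyl]-3-(4-hydroxy-3-methoxybenzyl)oxolan-2-one (CNP0233652.1)
Conditions: Bu4NF (6 equiv), AcOH (6 equiv), THF, 0 °C to rt
Reagents that add atoms: none
Why: Fluoride-induced desilylation, in which fluoride attacks silicon of the two aryl silyl ethers and of the benzylic silyl ether while the acetic acid buffer keeps the medium near neutral, so that neither an alkoxide (lactone migration to O7') nor a benzylic cation at C7' or C7'' (cyclisation onto ring A, epimerisation) is formed.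

Compound list
1 | 4-bromo-2-methoxyphenol | COc1cc(Br)ccc1O | starting material
2 | 1-(benzyloxy)-4-bromo-2-methoxybenzene | COc1cc(Br)ccc1OCc1ccccc1 | intermediate
3 | 3-methylidenecyclobutane-1-carbonitrile | C=C1CC(C#N)C1 | starting material
4 | [4-(benzyloxy)-3-methoxyphenyl]magnesium bromide | COc1cc([Mg]Br)ccc1OCc1ccccc1 | intermediate (not isolated)
5 | N-bromomagnesio ketimine of 6 | COc1cc(C(=N[Mg]Br)C2CC(=C)C2)ccc1OCc1ccccc1 | intermediate (not isolated)
6 | [4-(benzyloxy)-3-methoxyphenyl](3-methylidenecyclobutyl)methanone | COc1cc(C(=O)C2CC(=C)C2)ccc1OCc1ccccc1 | intermediate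
7 | (R)-[4-(benzyloxy)-3-methoxyphenyl](3-methylidenecyclobutyl)methanol | C=C1CC(C1)[C@@H](O)c1ccc(OCc2ccccc2)c(OC)c1 | intermediate
8 | TBS ether of 7 | C=C1CC(C1)[C@@H](O[Si](C)(C)C(C)(C)C)c1ccc(OCc2ccccc2)c(OC)c1 | intermediate
9 | 3-[(R)-[4-(benzyloxy)-3-methoxyphenyl](tert-butyldimethylsilyloxy)methyl]cyclobutan-1-one | O=C1CC(C1)[C@@H](O[Si](C)(C)C(C)(C)C)c1ccc(OCc2ccccc2)c(OC)c1 | intermediate (key-step precursor)
10 | Criegee adduct, 1-hydroperoxy-3-[(R)-aryl(silyloxy)methyl]cyclobutan-1-ol | OOC1(O)CC(C1)[C@@H](O[Si](C)(C)C(C)(C)C)c1ccc(OCc2ccccc2)c(OC)c1 | intermediate (not isolated)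
11 | (4R)-4-[(R)-[4-(benzyloxy)-3-methoxyphenyl](tert-butyldimethylsilyloxy)methyl]oxolan-2-one | O=C1C[C@H](CO1)[C@@H](O[Si](C)(C)C(C)(C)C)c1ccc(OCc2ccccc2)c(OC)c1 | intermediate (key-step product)
12 | vanillin | COc1cc(C=O)ccc1O | starting material
13 | 4-(tert-butyldimethylsilyloxy)-3-methoxybenzaldehyde | COc1cc(C=O)ccc1O[Si](C)(C)C(C)(C)C | intermediate
14 | [4-(tert-butyldimethylsilyloxy)-3-methoxyphenyl]methanol | COc1cc(CO)ccc1O[Si](C)(C)C(C)(C)C | intermediate
15 | [4-(bromomethyl)-2-methoxyphenoxy](tert-butyl)dimethylsilane | COc1cc(CBr)ccc1O[Si](C)(C)C(C)(C)C | intermediate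
16 | lithium enolate of 11 | [Li]OC1=C[C@H](CO1)[C@@H](O[Si](C)(C)C(C)(C)C)c1ccc(OCc2ccccc2)c(OC)c1 | intermediate (not isolated)
17 | (3R,4R)-trans-lactone with ring A (aryl OTBS), C7' OTBS and ring B OBn | COc1cc(C[C@H]2C(=O)OC[C@@H]2[C@@H](O[Si](C)(C)C(C)(C)C)c2ccc(OCc3ccccc3)c(OC)c2)ccc1O[Si](C)(C)C(C)(C)C | intermediate
18 | ring B phenol from 17 | COc1cc(C[C@H]2C(=O)OC[C@@H]2[C@@H](O[Si](C)(C)C(C)(C)C)c2ccc(O)c(OC)c2)ccc1O[Si](C)(C)C(C)(C)C | intermediate
19 | (R)-4-benzyloxazolidin-2-one | O=C1N[C@H](Cc2ccccc2)CO1 | starting material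
20 | bromoacetyl bromide | BrCC(Br)=O | starting material
21 | lithium salt of 19 | [Li]N1[C@H](Cc2ccccc2)COC1=O | intermediate (not isolated)
22 | (R)-4-benzyl-3-(bromoacetyl)oxazolidin-2-one | BrCC(=O)N1[C@H](Cc2ccccc2)COC1=O | intermediate
23 | ring B aryloxyacetyl imide | COc1cc(C[C@H]2C(=O)OC[C@@H]2[C@@H](O[Si](C)(C)C(C)(C)C)c2ccc(OCC(=O)N3[C@H](Cc4ccccc4)COC3=O)c(OC)c2)ccc1O[Si](C)(C)C(C)(C)C | intermediate
24 | (Z)-dibutylboron enolate of 23 | COc1cc(C[C@H]2C(=O)OC[C@@H]2[C@@H](O[Si](C)(C)C(C)(C)C)c2ccc(O/C=C(\OB(CCCC)CCCC)N3[C@H](Cc4ccccc4)COC3=O)c(OC)c2)ccc1O[Si](C)(C)C(C)(C)C | intermediate (not isolated)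
25 | dibutylboron aldolate of 26 | COc1cc(C[C@H]2C(=O)OC[C@@H]2[C@@H](O[Si](C)(C)C(C)(C)C)c2ccc(O[C@@H](C(=O)N3[C@H](Cc4ccccc4)COC3=O)[C@@H](OB(CCCC)CCCC)c5ccc(O[Si](C)(C)C(C)(C)C)c(OC)c5)c(OC)c2)ccc1O[Si](C)(C)C(C)(C)C | intermediate (not isolated)
26 | (2R,3S) syn-aldol adduct on the (R)-auxiliary | COc1cc(C[C@H]2C(=O)OC[C@@H]2[C@@H](O[Si](C)(C)C(C)(C)C)c2ccc(O[C@@H](C(=O)N3[C@H](Cc4ccccc4)COC3=O)[C@@H](O)c5ccc(O[Si](C)(C)C(C)(C)C)c(OC)c5)c(OC)c2)ccc1O[Si](C)(C)C(C)(C)C | intermediate
27 | tris-TBS threo-(7''S,8''S) diol | COc1cc(C[C@H]2C(=O)OC[C@@H]2[C@@H](O[Si](C)(C)C(C)(C)C)c2ccc(O[C@@H](CO)[C@@H](O)c5ccc(O[Si](C)(C)C(C)(C)C)c(OC)c5)c(OC)c2)ccc1O[Si](C)(C)C(C)(C)C | intermediate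
28 | CNP0233652.1, (8R,8'R,7'R,7''S,8''S) | COc1cc(C[C@H]2C(=O)OC[C@@H]2[C@@H](O)c2ccc(O[C@@H](CO)[C@@H](O)c3ccc(O)c(OC)c3)c(OC)c2)ccc1O | target

Total step count: 16 steps.
Longest linear sequence: 12 steps (steps 1–6, 10, 11, 13–16); steps 7–9 and step 12 are side branches.

Steps most likely to fail

1. Step 6, selection of the migrating CH2 group. The chiral acid may discriminate poorly between the two diastereotopic methylene groups, or the bias of the C7' centre may oppose it, so that oxygen is inserted on the wrong side. The fallback gives up catalyst control and uses the preset C7' centre for separation. It sets out from cyclobutanone 9: an ordinary peracid Baeyer–Villiger oxidation (3-chloroperbenzoic acid, NaHCO3, CH2Cl2, 0 °C) should give lactone 11 together with its C8' epimer, (4S)-4-[(R)-[4-(benzyloxy)-3-methoxyphenyl](tert-butyldimethylsilyloxy)methyl]oxolan-2-one F1. The two are diastereomers and would be separated by chromatography, and the route is rejoined at compound 11.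

2. Step 15, chemoselectivity of the hydride. Borohydride may attack the lactone carbonyl as well as the imide, or retro-aldol cleavage may set in under the basic conditions. The fallback splits the operation into hydrolysis and an acid-selective reduction. It sets out from aldol adduct 26: LiOH/H2O2 (THF/H2O, 0 °C, short contact) removes the auxiliary and should give the (2R,3S)-2-aryloxy-3-hydroxy-3-arylpropanoic acid F2. BH3·SMe2 (THF, 0 °C) then reduces the free carboxylic acid, which borane attacks far faster than a lactone, and the route is rejoined at diol 27.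

3. Step 3, enantioface discrimination. The oxazaborolidine may distinguish poorly between the aryl group and the alpha-branched cyclobutyl group, or the electron-rich ketone may react too slowly with catecholborane at low temperature. The fallback is reduction without stereocontrol followed by classical resolution. It sets out from ketone 6: NaBH4 (MeOH, 0 °C) gives the racemic carbinol F3. Esterification with (S)-2-methoxy-2-phenylacetic acid (DCC, DMAP, CH2Cl2) gives two diastereomers, the (S)-2-methoxy-2-phenylacetate of the (R)-carbinol F4 and the (S)-2-methoxy-2-phenylacetate of the (S)-carbinol F5, which are separated by chromatography. Methanolysis of F4 (K2CO3, MeOH, rt) rejoins the route at alcohol 7.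

Further compounds
F1 | step 6 | (4S)-4-[(R)-[4-(benzyloxy)-3-methoxyphenyl](tert-butyldimethylsilyloxy)methyl]oxolan-2-one | O=C1C[C@@H](CO1)[C@@H](O[Si](C)(C)C(C)(C)C)c1ccc(OCc2ccccc2)c(OC)c1
F2 | step 15 | (2R,3S)-3-[4-(tert-butyldimethylsilyloxy)-3-methoxyphenyl]-3-hydroxy-2-(ring B aryloxy)propanoic acid | COc1cc(C[C@H]2C(=O)OC[C@@H]2[C@@H](O[Si](C)(C)C(C)(C)C)c2ccc(O[C@@H](C(=O)O)[C@@H](O)c5ccc(O[Si](C)(C)C(C)(C)C)c(OC)c5)c(OC)c2)ccc1O[Si](C)(C)C(C)(C)C
F3 | step 3 | racemic [4-(benzyloxy)-3-methoxyphenyl](3-methylidenecyclobutyl)methanol | C=C1CC(C1)C(O)c1ccc(OCc2ccccc2)c(OC)c1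
F4 | step 3 | (R)-[4-(benzyloxy)-3-methoxyphenyl](3-methylidenecyclobutyl)methyl (S)-2-methoxy-2-phenylacetate | C=C1CC(C1)[C@@H](OC(=O)[C@@H](OC)c1ccccc1)c1ccc(OCc2ccccc2)c(OC)c1
F5 | step 3 | (S)-[4-(benzyloxy)-3-methoxyphenyl](3-methylidenecyclobutyl)methyl (S)-2-methoxy-2-phenylacetate | C=C1CC(C1)[C@H](OC(=O)[C@@H](OC)c1ccccc1)c1ccc(OCc2ccccc2)c(OC)c1
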